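The route rests on a [3+3] closure of ring A (labdane numbering): C2–C3 and C5–C10 are made in one anionic domino. The C1 carbonyl of a 2-methyl-1,3-diketone makes both flanking carbons, C2 and C10, nucleophilic in turn; C3 and C5 sit as electrophiles (sulfinimine, enone) on either side of the quaternary C4. The precursors are the dianion of an acyclic diketone that already carries the side chain and a nine-carbon keto-sulfinimine; the chiral N–S group on C3, a carbon that is CH2 in the target, steers C5 and C10 and is later expelled. Robinson-type closure of ring B and reductive enolate chemistry finish the Δ7 core.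

Key step: step 8

Remark: atoms are numbered as in labdane (ring A: C1–C5, C10; ring B: C5–C10; C17 on C8, C18/C19 on C4, C20 on C10, side chain C11–C16).
Remark: 3-hydroxy-2,2-dimethylpropanal, diethyl (2-oxobutyl)phosphonate, 3-methylpentane-2,4-dione, (S)-tert-butanesulfinamide and Meldrum's acid are taken as commercial.

Step 1
Reactants: 1 3-methylbut-2-en-1-ol
Product: 2 tert-butyl(dimethyl)[(3-methylbut-2-en-1-yl)oxy]silane
Conditions: TBSCl, imidazole, CH2Cl2, 0 to 23 °C
Reagents that add atoms: tert-butyldimethylsilyl chloride, CC(C)(C)[Si](C)(C)Cl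
Why: Standard O-silylation of a primary alcohol; the silyl ether tolerates the strong bases used later.

Step 2
Reactants: 2 tert-butyl(dimethyl)[(3-methylbut-2-en-1-yl)oxy]silane
Product: 3 (2E)-4-{[tert-butyl(dimethyl)silyl]oxy}-2-methylbut-2-en-1-ol
Conditions: SeO2 (0.5 equiv), t-BuOOH, CH2Cl2, 23 °C
Reagents that add atoms: selenium dioxide, O=[Se]=O (oxygen carrier); tert-butyl hydroperoxide, CC(C)(C)OO (terminal oxidant)
Why: Sharpless SeO2/t-BuOOH allylic oxidation (ene reaction, then [2,3]-shift) should hydroxylate the E methyl group of the trisubstituted alkene, which fixes the 13E geometry of the side chain.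

Step 3
Reactants: 3 (2E)-4-{[tert-butyl(dimethyl)silyl]oxy}-2-methylbut-2-en-1-ol
Product: 4 {[(2E)-4-bromo-3-methylbut-2-en-1-yl]oxy}(tert-butyl)dimethylsilane
Conditions: CBr4, PPh3, CH2Cl2, 0 °C
Reagents that add atoms: carbon tetrabromide, BrC(Br)(Br)Br
Why: Appel bromination of a primary allylic alcohol under neutral conditions, without allylic transposition or loss of the E geometry.

Step 4
Reactants: 5 3-methylpentane-2,4-dione; 4 {[(2E)-4-bromo-3-methylbut-2-en-1-yl]oxy}(tert-butyl)dimethylsilane
Product: 7 (7E)-9-{[tert-butyl(dimethyl)silyl]oxy}-3,7-dimethylnon-7-ene-2,4-dione, via dilithio dianion 6 (not isolated)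
Conditions: LiN(iPr)2 (2.1 equiv), THF, −78 to 0 °C; then 4, −78 to 0 °C; aq NH4Cl
Reagents that add atoms: none
Why: γ-Alkylation of a 1,3-diketone dianion (Hauser, Huckin–Weiler): the terminal CH2 carbanion is the most reactive site and displaces the allylic bromide by SN2, giving C9–C16 and C20 of the target in one piece (the C10 centre of 7 is enolisable and is fixed only in step 8).

Step 5
Reactants: 8 3-hydroxy-2,2-dimethylpropanal; 9 diethyl (2-oxobutyl)phosphonate
Product: 10 (4E)-7-hydroxy-6,6-dimethylhept-4-en-3-one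
Conditions: LiCl, iPr2NEt, MeCN, 23 °C
Reagents that add atoms: none
Why: Horner–Wadsworth–Emmons olefination under Masamune–Roush conditions, mild enough for the free β-hydroxy aldehyde, should give the E enone.

Step 6
Reactants: 10 (4E)-7-hydroxy-6,6-dimethylhept-4-en-3-one
Product: 11 (3E)-2,2-dimethyl-5-oxohept-3-enal
Conditions: Dess–Martin periodinane, NaHCO3, CH2Cl2, 0 to 23 °C
Reagents that add atoms: none
Why: Dess–Martin oxidation of the neopentyl primary alcohol; the aldehyde has no α-hydrogen, so it can neither enolise nor move into conjugation.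

Step 7
Reactants: 11 (3E)-2,2-dimethyl-5-oxohept-3-enal; 12 (S)-2-methylpropane-2-sulfinamide
Product: 13 (S)-N-[(1E,3E)-2,2-dimethyl-5-oxohept-3-en-1-ylidene]-2-methylpropane-2-sulfinamide
Conditions: Ti(OEt)4, THF, 23 °C
Reagents that add atoms: none
Why: Ellman condensation: the aldehyde, far more reactive than the enone carbonyl, gives the E N-sulfinyl aldimine, and the sulfur configuration of 12 is carried over unchanged.

Step 8
Reactants: 7 (7E)-9-{[tert-butyl(dimethyl)silyl]oxy}-3,7-dimethylnon-7-ene-2,4-dione; 13 (S)-N-[(1E,3E)-2,2-dimethyl-5-oxohept-3-en-1-ylidene]-2-methylpropane-2-sulfinamide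
Product: 16 (S)-N-[2,2,4-trimethyl-5-oxo-3-(2-oxobutyl)-4-{(4E)-6-[tert-butyl(dimethyl)silyl]oxy-4-methylhex-4-enoyl}cyclohexyl]-2-methylpropane-2-sulfinamide (ring-A cyclohexanone; 3R; H-5 trans to CH3-20; C5 and C10 as in 24), via dilithio dianion 14 (not isolated), via Mannich adduct 15 (not isolated)
Conditions: 7 (1.3 equiv), LiN(iPr)2 (2.05 equiv per 7), THF, −78 to 0 °C; 13, −78 °C; then 23 °C; aq NH4Cl
Reagents that add atoms: none
Why: The 1,3-diketone dianion adds through its terminal CH2 (C2) to the sulfinimine carbon C3 in a lithium-bridged six-membered chair (Ellman–Davis Mannich addition), the (S)-sulfinyl group exposing the Re face so that the 3R amide should form; the remaining lithium diketonate then adds through C10 to C5 of the tethered enone (intramolecular Michael addition), so the sequence is a domino Mannich–Michael [3+3] annulation, closest in type to the cyclisation of 1,3-dicarbonyl dianions with 1,3-bis-electrophiles. Ring A closes in the favoured 6-(enolendo)-exo-trig mode, helped by the gem-dimethyl group at C4. C10 and C5 are set in a chair in which lithium still bridges N and O1 and so holds the C3–N bond axial, the planar chelated diketonate places its acyl carbon C9 equatorial and CH3-20 axial, and the enone arm on C5 is equatorial; this gives H-5 trans to CH3-20 with the absolute sense dictated by C3. The step needs C2 to choose C=N over the enone carbonyl (irreversible Mannich addition against reversible ketone addition at −78 °C) and C- over O-alkylation in the ring closure (the oxa-Michael adduct can revert).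

Step 9
Reactants: 16 ring-A cyclohexanone
Product: 17 15-{[tert-butyl(dimethyl)silyl]oxy}labda-2,8,13E-triene-1,7-dione (H-5 trans to CH3-20; C5 and C10 as in 24)
Conditions: pyrrolidine, AcOH, toluene, 90 °C; then DBU, 90 °C
Reagents that add atoms: none
Why: Pyrrolidine forms the enamine of the unhindered ethyl ketone, whose C8 attacks the C9 ketone (Robinson-type aldol cyclodehydration, ring B), and the β-sulfinamido ketone loses the sulfinamide by E1cB elimination like an aldol dehydration, erasing the auxiliary centre at C3; C5 and C10 are untouched.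

Step 10
Reactants: 17 15-{[tert-butyl(dimethyl)silyl]oxy}labda-2,8,13E-triene-1,7-dione
Product: 19 15-{[tert-butyl(dimethyl)silyl]oxy}labda-1,7,13E-triene-1,7-diyl bis(trifluoromethanesulfonate) (9α-H, as in 24), via dilithium bis-enolate 18 (not isolated)
Conditions: Li (4.4 equiv), t-BuOH (2 equiv), NH3–THF, −78 °C; NH3 off; PhNTf2, THF, 0 to 23 °C
Reagents that add atoms: N-phenylbis(trifluoromethanesulfonimide), O=S(=O)(N(c1ccccc1)S(=O)(=O)C(F)(F)F)C(F)(F)F
Why: Dissolving-metal reduction of both enones gives the two regiodefined lithium enolates (C1=C2 and C7=C8), C9 being protonated axially on the face opposite CH3-20 so that H-9 is α and the side chain equatorial; O-triflation of such enolates with PhNTf2 is the McMurry–Scott enol triflate synthesis.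

Step 11
Reactants: 19 bis(enol triflate)
Product: 20 tert-butyl(dimethyl)silyl ether of labda-1,7,13E-trien-15-ol (C5, C9, C10 as in 24)
Conditions: Pd(OAc)2 (cat.), PPh3, Bu3N, HCO2H, DMF, 60 °C
Reagents that add atoms: none
Why: Palladium-catalysed formate reduction of enol triflates (Cacchi) replaces each OTf by H without moving the double bonds, which puts the trisubstituted alkene at C7=C8; the allylic silyl ether does not ionise with zerovalent palladium.

Step 12
Reactants: 20 tert-butyl(dimethyl)silyl ether of labda-1,7,13E-trien-15-ol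
Product: 21 tert-butyl(dimethyl)silyl ether of (5S,9S,10S)-labda-7,13E-dien-15-ol
Conditions: H2 (1 atm), RhCl(PPh3)3 (cat.), benzene–EtOH, 23 °C
Reagents that add atoms: none
Why: Homogeneous hydrogenation with RhCl(PPh3)3 should reduce the cis-disubstituted C1=C2 alkene much faster than the two trisubstituted alkenes; no stereocentre is touched.

Step 13
Reactants: 21 tert-butyl(dimethyl)silyl ether of (5S,9S,10S)-labda-7,13E-dien-15-ol
Product: 22 (5S,9S,10S)-labda-7,13E-dien-15-ol
Conditions: Bu4NF, THF, 0 to 23 °C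
Reagents that add atoms: none
Why: Fluoride cleavage of the silyl ether, neutral toward the alkenes.

Step 14
Reactants: 22 (5S,9S,10S)-labda-7,13E-dien-15-ol; 23 2,2-dimethyl-1,3-dioxane-4,6-dione (Meldrum's acid)
Product: 24 3-{[(5S,9S,10S)-labda-7,13E-dien-15-yl]oxy}-3-oxopropanoic acid (CNP0279336.1)
Conditions: toluene, 100 °C
Reagents that add atoms: none
Why: Thermal ring-opening acylation of an alcohol by Meldrum's acid with loss of acetone gives the hydrogen malonate directly, with no protecting group on the acid.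

Compound list
1 | 3-methylbut-2-en-1-ol | CC(C)=CCO | starting material
2 | tert-butyl(dimethyl)[(3-methylbut-2-en-1-yl)oxy]silane | CC(C)=CCO[Si](C)(C)C(C)(C)C | intermediate
3 | (2E)-4-{[tert-butyl(dimethyl)silyl]oxy}-2-methylbut-2-en-1-ol | OC/C(C)=C/CO[Si](C)(C)C(C)(C)C | intermediate
4 | {[(2E)-4-bromo-3-methylbut-2-en-1-yl]oxy}(tert-butyl)dimethylsilane | BrC/C(C)=C/CO[Si](C)(C)C(C)(C)C | intermediate
5 | 3-methylpentane-2,4-dione | CC(=O)C(C)C(C)=O | starting material
6 | dilithio dianion of 5 (bis-enolate form) | [Li+].[Li+].C=C([O-])C(C)=C(C)[O-] | intermediate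
7 | (7E)-9-{[tert-butyl(dimethyl)silyl]oxy}-3,7-dimethylnon-7-ene-2,4-dione (C3 of the chain enolisable) | CC(=O)C(C)C(=O)CC/C(C)=C/CO[Si](C)(C)C(C)(C)C | intermediate
8 | 3-hydroxy-2,2-dimethylpropanal | OCC(C)(C)C=O | starting material
9 | diethyl (2-oxobutyl)phosphonate | CCC(=O)CP(=O)(OCC)OCC | starting material
10 | (4E)-7-hydroxy-6,6-dimethylhept-4-en-3-one | CCC(=O)/C=C/C(C)(C)CO | intermediate
11 | (3E)-2,2-dimethyl-5-oxohept-3-enal | CCC(=O)/C=C/C(C)(C)C=O | intermediate
12 | (S)-2-methylpropane-2-sulfinamide | CC(C)(C)[S@](=O)N | starting material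
13 | (S)-N-[(1E,3E)-2,2-dimethyl-5-oxohept-3-en-1-ylidene]-2-methylpropane-2-sulfinamide | CC(C)(C)[S@](=O)/N=C/C(C)(C)/C=C/C(=O)CC | intermediate
14 | dilithio dianion of 7 (bis-enolate form) | [Li+].[Li+].C=C([O-])C(C)=C([O-])CC/C(C)=C/CO[Si](C)(C)C(C)(C)C | intermediate
15 | open-chain Mannich adduct: C2–C3 joined, 3R carbon bearing the (S)-tert-butylsulfinylamino group, enone intact (neutral form of the dilithium salt) | CCC(=O)/C=C/C(C)(C)[C@H](N[S@@](=O)C(C)(C)C)CC(=O)C(C)C(=O)CC/C(C)=C/CO[Si](C)(C)C(C)(C)C | intermediate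
16 | ring-A cyclohexanone: (S)-N-[2,2,4-trimethyl-5-oxo-3-(2-oxobutyl)-4-{(4E)-6-[tert-butyl(dimethyl)silyl]oxy-4-methylhex-4-enoyl}cyclohexyl]-2-methylpropane-2-sulfinamide; 3R, N on the face opposite CH3-20, H-5 trans to CH3-20 | CCC(=O)C[C@H]1C(C)(C)[C@H](N[S@@](=O)C(C)(C)C)CC(=O)[C@]1(C)C(=O)CC/C(C)=C/CO[Si](C)(C)C(C)(C)C | intermediate
17 | 15-{[tert-butyl(dimethyl)silyl]oxy}labda-2,8,13E-triene-1,7-dione | CC1=C(CC/C(C)=C/CO[Si](C)(C)C(C)(C)C)[C@@]2(C)C(=O)C=CC(C)(C)[C@@H]2CC1=O | intermediate
18 | dilithium 1,7-bis-enolate of the tetrahydro derivative of 17 (9α-H) | [Li+].[Li+].CC1=C([O-])C[C@H]2C(C)(C)CC=C([O-])[C@]2(C)[C@H]1CC/C(C)=C/CO[Si](C)(C)C(C)(C)C | intermediate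
19 | 15-{[tert-butyl(dimethyl)silyl]oxy}labda-1,7,13E-triene-1,7-diyl bis(trifluoromethanesulfonate) | CC1=C(OS(=O)(=O)C(F)(F)F)C[C@H]2C(C)(C)CC=C(OS(=O)(=O)C(F)(F)F)[C@]2(C)[C@H]1CC/C(C)=C/CO[Si](C)(C)C(C)(C)C | intermediate
20 | tert-butyl(dimethyl)silyl ether of labda-1,7,13E-trien-15-ol | CC1=CC[C@H]2C(C)(C)CC=C[C@]2(C)[C@H]1CC/C(C)=C/CO[Si](C)(C)C(C)(C)C | intermediate
21 | tert-butyl(dimethyl)silyl ether of (5S,9S,10S)-labda-7,13E-dien-15-ol | CC1=CC[C@H]2C(C)(C)CCC[C@]2(C)[C@H]1CC/C(C)=C/CO[Si](C)(C)C(C)(C)C | intermediate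
22 | (5S,9S,10S)-labda-7,13E-dien-15-ol | CC1=CC[C@H]2C(C)(C)CCC[C@]2(C)[C@H]1CC/C(C)=C/CO | intermediate
23 | 2,2-dimethyl-1,3-dioxane-4,6-dione (Meldrum's acid) | CC1(C)OC(=O)CC(=O)O1 | starting material
24 | 3-{[(5S,9S,10S)-labda-7,13E-dien-15-yl]oxy}-3-oxopropanoic acid | CC1=CC[C@H]2C(C)(C)CCC[C@]2(C)[C@H]1CC/C(C)=C/COC(=O)CC(=O)O | target

Total step count: 14. Longest linear sequence: 11 steps (steps 1–4, then 8–14).

Steps most likely to fail

Step 8. The dianion may be quenched by proton transfer from the ethyl ketone, C2 may add to the enone carbonyl, or facial control in the ring closure may be lost if the lithium bridge between N and O1 is not kept. The fallback separates bond formation from stereocontrol and sets out from 7 and 11. The dianion 14 adds to the aldehyde 11 (γ-aldol) to give, after work-up, the β-hydroxy diketone F1 as a mixture at C3. A bifunctional cinchona base catalyst (a 6′-hydroxy, 9-O-aryl cupreidine or cupreine, pseudoenantiomer as required for the drawn product) then effects a catalyst-controlled enantioselective intramolecular Michael addition to the hydroxy cyclohexanone F2. Under the conditions of step 9, F2 dehydrates and closes ring B, and the route is rejoined at 17.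

Step 9. The aldol closure may run in the wrong direction (C11 onto the C7 ketone), or the 1,3-diketone may reopen by retro-Michael cleavage before ring B forms. The fallback replaces the amine-mediated condensation by a directed Mukaiyama aldol and sets out from 16. TMSOTf/Et3N at −78 °C silylates only the unhindered ethyl ketone on its ethyl side to give the Z silyl enol ether F3. TiCl4 in CH2Cl2 then closes C8 onto C9 to give the β-hydroxy ketone F4. Dehydration and sulfinamide elimination (MsCl, Et3N, then DBU) return the route to 17.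

Step 10. The allylic C15–O bond may be cleaved reductively, protonation at C9 may lack face selectivity, or O-sulfonylation of the hindered C1 enolate may be incomplete. The fallback avoids dissolving metal and sets out from 17. Luche reduction (NaBH4, CeCl3·7H2O, MeOH) gives the bis-allylic diol F5 (7β-OH expected from axial hydride delivery). Myers reductive transposition (2-nitrobenzenesulfonylhydrazide, PPh3, diethyl azodicarboxylate, −30 to 23 °C) proceeds through the bis-diazene F6. Loss of N2 delivers hydrogen suprafacially to C3 and to the α face of C9 while the double bonds move to C1=C2 and C7=C8, and the route is rejoined at 20.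

Further compounds
F1 | step 8 | β-hydroxy diketone from aldol addition of 14 to 11 (C3 epimers) | CCC(=O)/C=C/C(C)(C)C(O)CC(=O)C(C)C(=O)CC/C(C)=C/CO[Si](C)(C)C(C)(C)C
F2 | step 8 | 3-hydroxy analogue of 16 (C3 epimers; C5 and C10 as in 24) | CCC(=O)C[C@H]1C(C)(C)C(O)CC(=O)[C@]1(C)C(=O)CC/C(C)=C/CO[Si](C)(C)C(C)(C)C
F3 | step 9 | Z trimethylsilyl enol ether of the ethyl ketone of 16 (C7=C8) | C/C=C(\O[Si](C)(C)C)C[C@H]1C(C)(C)[C@H](N[S@@](=O)C(C)(C)C)CC(=O)[C@]1(C)C(=O)CC/C(C)=C/CO[Si](C)(C)C(C)(C)C
F4 | step 9 | bicyclic β-hydroxy ketone (9-hydroxy-1,7-dione, 3-sulfinamide; C8 and C9 epimers) | CC1C(=O)C[C@H]2C(C)(C)[C@H](N[S@@](=O)C(C)(C)C)CC(=O)[C@]2(C)C1(O)CC/C(C)=C/CO[Si](C)(C)C(C)(C)C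
F5 | step 10 | 15-{[tert-butyl(dimethyl)silyl]oxy}labda-2,8,13E-triene-1,7-diol | CC1=C(CC/C(C)=C/CO[Si](C)(C)C(C)(C)C)[C@@]2(C)C(O)C=CC(C)(C)[C@@H]2CC1O
F6 | step 10 | 1,7-bis(diazenyl) analogue of F5 | CC1=C(CC/C(C)=C/CO[Si](C)(C)C(C)(C)C)[C@@]2(C)C(N=N)C=CC(C)(C)[C@@H]2CC1N=N
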